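The 1,2‑dioxane ring (O1–O2–C3–C4–C5–C6) is cut at C3–C4 and C5–C6, the two bonds that tie the peroxide‑bearing carbons C3 and C6 to the C4–C5 ethano bridge. The key step exploits that each of these carbons carries a peroxide oxygen and can be made electrophilic as a peroxycarbenium ion, so a (Z)‑1‑stannyl‑2‑silylethene can act as a two‑carbon 1,2‑dinucleophile. In one flask a silyl peroxyacetal (C1–C3, from a chiral hydroxy ester) is vinylated at C3, then (5E,9E)‑farnesylacetone (C6 with its methyl and triene chain) is condensed on the same peroxide and the vinylsilane closes the ring at quaternary C6. Diimide saturation and oxidation of C1 to the methyl ester finish the route.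

Key step: step 8

Remark: atom labels C1–C6, O1 and O2 are those of the target (C1 ester carbon, C2 its α‑carbon, C3 the ring carbon with the side chain, C6 the ring carbon with methyl and chain). The acetal carbon of 5 and 6 and the ketal carbon of 15 are epimer mixtures of no consequence, because both carbons become planar cations in step 8.

Step 1
Reactants: 1 methyl (S)-3-hydroxy-2-methylpropanoate
Product: 2 methyl (S)-3-[(tert-butyldiphenylsilyl)oxy]-2-methylpropanoate
Conditions: TBDPSCl, imidazole, CH2Cl2, 0 °C to rt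
Reagents that add atoms: tert-butyl(chloro)diphenylsilane, CC(C)(C)[Si](Cl)(c1ccccc1)c1ccccc1
Why: Standard silylation of a primary alcohol that leaves the C2 stereocentre untouched.

Step 2
Reactants: 2 methyl (S)-3-[(tert-butyldiphenylsilyl)oxy]-2-methylpropanoate
Product: 3 (S)-3-[(tert-butyldiphenylsilyl)oxy]-2-methylpropanal
Conditions: i-Bu2AlH (1.1 equiv), CH2Cl2, −78 °C; MeOH, then aq. KNaC4H4O6
Reagents that add atoms: none
Why: Partial reduction of the ester through an aluminium hemiacetal that is stable at −78 °C should give the aldehyde without epimerisation if it is used promptly.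

Step 3
Reactants: 3 (S)-3-[(tert-butyldiphenylsilyl)oxy]-2-methylpropanal
Product: 4 (S)-tert-butyl(3,3-dimethoxy-2-methylpropoxy)diphenylsilane
Conditions: HC(OMe)3, MeOH, PPTS (cat.), rt
Reagents that add atoms: trimethyl orthoformate, COC(OC)OC; methanol, CO
Why: Acid‑catalysed acetalisation with the orthoformate as water scavenger, under acid mild enough not to enolise the α‑stereocentre.

Step 4
Reactants: 4 (S)-tert-butyl(3,3-dimethoxy-2-methylpropoxy)diphenylsilane
Product: 5 (1RS,2S)-3-[(tert-butyldiphenylsilyl)oxy]-1-methoxy-2-methylpropyl hydroperoxide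
Conditions: anhydrous H2O2 in Et2O (5 equiv), camphorsulfonic acid (cat.), 0 °C
Reagents that add atoms: hydrogen peroxide, OO
Why: Acid‑catalysed transperoxyacetalisation, in which the oxocarbenium ion of the acetal is captured by hydrogen peroxide, is the classical route to α‑alkoxy hydroperoxides.

Step 5
Reactants: 5 (1RS,2S)-3-[(tert-butyldiphenylsilyl)oxy]-1-methoxy-2-methylpropyl hydroperoxide
Product: 6 tert-butyl{(2S)-3-methoxy-2-methyl-3-[(triethylsilyl)peroxy]propoxy}diphenylsilane (both epimers at the acetal carbon)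
Conditions: Et3SiOTf, 2,6-lutidine, CH2Cl2, −78 °C
Reagents that add atoms: triethylsilyl trifluoromethanesulfonate, CC[Si](CC)(CC)OS(=O)(=O)C(F)(F)F
Why: O‑Silylation of the hydroperoxide gives a silyl peroxyacetal, the established precursor type of silylated peroxycarbenium ions.

Step 6
Reactants: 7 acetylene; 8 tributyl(trimethylsilyl)stannane
Product: 9 (Z)-tributyl[2-(trimethylsilyl)ethenyl]stannane
Conditions: Pd(PPh3)4 (2 mol %), THF, 60 °C, sealed vessel
Reagents that add atoms: none
Why: Alkyne silylstannation catalysed by zerovalent palladium (oxidative addition of Si–Sn, syn insertion, reductive elimination) delivers the cis adduct, hence the (Z) olefin.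

Step 7
Reactants: 10 (2E,6E)-1-bromo-3,7,11-trimethyldodeca-2,6,10-triene (farnesyl bromide); 11 pentane-2,4-dione
Product: 13 (5E,9E)-6,10,14-trimethylpentadeca-5,9,13-trien-2-one (farnesylacetone), via 3-farnesylpentane-2,4-dione 12 (not isolated)
Conditions: K2CO3, EtOH, reflux
Reagents that add atoms: none
Why: C‑Alkylation of acetylacetone by SN2 at the primary allylic bromide (E geometry kept) followed by in situ ethanolysis (retro‑Claisen deacetylation) is the classical one‑pot methyl ketone synthesis.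

Step 8
Reactants: 6 tert-butyl{(2S)-3-methoxy-2-methyl-3-[(triethylsilyl)peroxy]propoxy}diphenylsilane; 9 (Z)-tributyl[2-(trimethylsilyl)ethenyl]stannane; 13 (5E,9E)-6,10,14-trimethylpentadeca-5,9,13-trien-2-one
Product: 16 tert-butyl({(2S)-2-[(3S,6R)-6-methyl-6-[(3E,7E)-4,8,12-trimethyltrideca-3,7,11-trien-1-yl]-3,6-dihydro-1,2-dioxin-3-yl]propyl}oxy)diphenylsilane, via allylic silyl peroxide 14 (not isolated), via mixed silyl peroxyketal 15 (not isolated)
Conditions: 6 (1.1 equiv), 9 (1.0 equiv), TMSOTf (1.1 equiv), 2,6-di-tert-butyl-4-methylpyridine (0.3 equiv), CH2Cl2, −78 °C; then 13 (1.0 equiv), TMSOTf (0.2 equiv), −78 to −40 °C; aq. NaHCO3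
Reagents that add atoms: none
Why: Proposed new method: TMSOTf ionises the methoxy group of 6 to a silylated peroxycarbenium ion at C3 that is attacked at the tin‑bearing carbon of 9 (ipso‑destannylation with retention through a β‑stannyl cation) to form C3–C4 and (Z)‑vinylsilane 14, after which ketone 13 condenses with the silyl peroxide to peroxyketal 15, whose ionisation gives the ketone‑derived peroxycarbenium ion at C6 that is captured at the silicon‑bearing carbon C5 with loss of the silyl group, forming C5–C6 and the C4=C5 ring olefin. The closest known reaction types are the Lewis‑acid substitution and alkene annulation of peroxyacetals and silyl peroxyketals through peroxycarbenium ions and the vinylsilane‑terminated silyl‑Prins cyclisation of oxocarbenium ions to dihydropyrans. The 3,6‑dihydro‑1,2‑dioxine closes 6‑endo‑trig on the vinylsilane, the five‑membered exo mode being disfavoured because it would put the cation α instead of β to silicon, and the (Z) geometry places silicon pseudo‑axial for hyperconjugative assistance. C3 is set in the intermolecular event by Felkin–Anh addition anti to the CH2OTBDPS group of the α‑branched cation (2,3‑syn), both acetal epimers of 6 converging through the planar ion, and C6 is set in the ring closure by a chair‑like transition state with the C3 substituent pseudo‑equatorial and the homofarnesyl chain anti to the O–O bond of the (E)‑peroxycarbenium ion, hence pseudo‑equatorial and trans to the C3 substituent with the methyl group cis. The step needs the peroxycarbenium ions to react with the vinylmetal carbons and not with the three trisubstituted olefins of 13, which is secured by using 9 as the limiting reagent, by the intramolecular ring closure (the nearest chain olefin could only give a four‑ or five‑membered ring) and by the hindered pyridine that suppresses proton‑initiated polyene cyclisation; the discrimination of methyl against the chain at C6 is expected to be moderate only and the minor C6 epimer is removed by chromatography.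

Step 9
Reactants: 16 tert-butyl({(2S)-2-[(3S,6R)-6-methyl-6-[(3E,7E)-4,8,12-trimethyltrideca-3,7,11-trien-1-yl]-3,6-dihydro-1,2-dioxin-3-yl]propyl}oxy)diphenylsilane
Product: 17 tert-butyl({(2S)-2-[(3S,6R)-6-methyl-6-[(3E,7E)-4,8,12-trimethyltrideca-3,7,11-trien-1-yl]-1,2-dioxan-3-yl]propyl}oxy)diphenylsilane
Conditions: KO2CN=NCO2K (excess), AcOH, MeOH/CH2Cl2, 0 °C to rt
Reagents that add atoms: none
Why: Diimide made in situ transfers hydrogen in a concerted syn fashion to the cis‑disubstituted ring olefin much faster than to the trisubstituted chain olefins and does not cleave the O–O bond, and the acidic medium avoids Kornblum–DeLaMare opening of the allylic C3–H peroxide.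

Step 10
Reactants: 17 tert-butyl({(2S)-2-[(3S,6R)-6-methyl-6-[(3E,7E)-4,8,12-trimethyltrideca-3,7,11-trien-1-yl]-1,2-dioxan-3-yl]propyl}oxy)diphenylsilane
Product: 18 (2S)-2-[(3S,6R)-6-methyl-6-[(3E,7E)-4,8,12-trimethyltrideca-3,7,11-trien-1-yl]-1,2-dioxan-3-yl]propan-1-ol
Conditions: Bu4NF, AcOH (1:1), THF, 0 °C to rt
Reagents that add atoms: none
Why: Fluoride cleavage of the silyl ether, buffered with acetic acid so that the base‑sensitive secondary peroxide carbon C3 is not deprotonated.

Step 11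
Reactants: 18 (2S)-2-[(3S,6R)-6-methyl-6-[(3E,7E)-4,8,12-trimethyltrideca-3,7,11-trien-1-yl]-1,2-dioxan-3-yl]propan-1-ol
Product: 19 (2R)-2-[(3S,6R)-6-methyl-6-[(3E,7E)-4,8,12-trimethyltrideca-3,7,11-trien-1-yl]-1,2-dioxan-3-yl]propanoic acid
Conditions: TEMPO (cat.), PhI(OAc)2 (2.2 equiv), MeCN/H2O, 0 °C to rt
Reagents that add atoms: water, O
Why: Oxoammonium‑mediated oxidation of the primary alcohol through the aldehyde hydrate to the acid runs near neutral pH and should tolerate the dialkyl peroxide and the trisubstituted olefins without epimerising C2.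

Step 12
Reactants: 19 (2R)-2-[(3S,6R)-6-methyl-6-[(3E,7E)-4,8,12-trimethyltrideca-3,7,11-trien-1-yl]-1,2-dioxan-3-yl]propanoic acid
Product: 20 methyl (2R)-2-[(3S,6R)-6-methyl-6-[(3E,7E)-4,8,12-trimethyltrideca-3,7,11-trien-1-yl]-1,2-dioxan-3-yl]propanoate
Conditions: TMSCHN2, MeOH/toluene, 0 °C
Reagents that add atoms: (trimethylsilyl)diazomethane, C[Si](C)(C)C=[N+]=[N-]
Why: O‑Methylation of the acid through a methyldiazonium ion needs no base, so neither C2 nor the peroxide is put at risk.

Compound list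
1 | methyl (S)-3-hydroxy-2-methylpropanoate | OC[C@H](C)C(=O)OC | starting material
2 | methyl (S)-3-[(tert-butyldiphenylsilyl)oxy]-2-methylpropanoate | CC(C)(C)[Si](c1ccccc1)(c1ccccc1)OC[C@H](C)C(=O)OC | intermediate
3 | (S)-3-[(tert-butyldiphenylsilyl)oxy]-2-methylpropanal | CC(C)(C)[Si](c1ccccc1)(c1ccccc1)OC[C@H](C)C=O | intermediate
4 | (S)-tert-butyl(3,3-dimethoxy-2-methylpropoxy)diphenylsilane | CC(C)(C)[Si](c1ccccc1)(c1ccccc1)OC[C@H](C)C(OC)OC | intermediate
5 | (1RS,2S)-3-[(tert-butyldiphenylsilyl)oxy]-1-methoxy-2-methylpropyl hydroperoxide | CC(C)(C)[Si](c1ccccc1)(c1ccccc1)OC[C@H](C)C(OC)OO | intermediate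
6 | tert-butyl{(2S)-3-methoxy-2-methyl-3-[(triethylsilyl)peroxy]propoxy}diphenylsilane (both acetal epimers) | CC(C)(C)[Si](c1ccccc1)(c1ccccc1)OC[C@H](C)C(OC)OO[Si](CC)(CC)CC | intermediate
7 | acetylene | C#C | starting material
8 | tributyl(trimethylsilyl)stannane | CCCC[Sn](CCCC)(CCCC)[Si](C)(C)C | starting material
9 | (Z)-tributyl[2-(trimethylsilyl)ethenyl]stannane | CCCC[Sn](CCCC)(CCCC)/C=C\[Si](C)(C)C | intermediate
10 | (2E,6E)-1-bromo-3,7,11-trimethyldodeca-2,6,10-triene | BrC/C=C(\C)CC/C=C(\C)CCC=C(C)C | starting material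
11 | pentane-2,4-dione | CC(=O)CC(C)=O | starting material
12 | 3-[(2E,6E)-3,7,11-trimethyldodeca-2,6,10-trien-1-yl]pentane-2,4-dione | CC(=O)C(C/C=C(\C)CC/C=C(\C)CCC=C(C)C)C(C)=O | intermediate
13 | (5E,9E)-6,10,14-trimethylpentadeca-5,9,13-trien-2-one | CC(=O)CC/C=C(\C)CC/C=C(\C)CCC=C(C)C | intermediate
14 | triethyl({(3R,4S,1Z)-5-[(tert-butyldiphenylsilyl)oxy]-4-methyl-1-(trimethylsilyl)pent-1-en-3-yl}peroxy)silane | CC(C)(C)[Si](c1ccccc1)(c1ccccc1)OC[C@H](C)[C@@H](OO[Si](CC)(CC)CC)/C=C\[Si](C)(C)C | intermediate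
15 | (5E,9E)-2-({(3R,4S,1Z)-5-[(tert-butyldiphenylsilyl)oxy]-4-methyl-1-(trimethylsilyl)pent-1-en-3-yl}peroxy)-6,10,14-trimethyl-2-[(trimethylsilyl)oxy]pentadeca-5,9,13-triene (both ketal epimers) | CC(C)(C)[Si](c1ccccc1)(c1ccccc1)OC[C@H](C)[C@@H](OOC(C)(CC/C=C(\C)CC/C=C(\C)CCC=C(C)C)O[Si](C)(C)C)/C=C\[Si](C)(C)C | intermediate
16 | tert-butyl({(2S)-2-[(3S,6R)-6-methyl-6-[(3E,7E)-4,8,12-trimethyltrideca-3,7,11-trien-1-yl]-3,6-dihydro-1,2-dioxin-3-yl]propyl}oxy)diphenylsilane | CC(C)(C)[Si](c1ccccc1)(c1ccccc1)OC[C@H](C)[C@@H]1C=C[C@@](C)(CC/C=C(\C)CC/C=C(\C)CCC=C(C)C)OO1 | intermediate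
17 | tert-butyl({(2S)-2-[(3S,6R)-6-methyl-6-[(3E,7E)-4,8,12-trimethyltrideca-3,7,11-trien-1-yl]-1,2-dioxan-3-yl]propyl}oxy)diphenylsilane | CC(C)(C)[Si](c1ccccc1)(c1ccccc1)OC[C@H](C)[C@@H]1CC[C@@](C)(CC/C=C(\C)CC/C=C(\C)CCC=C(C)C)OO1 | intermediate
18 | (2S)-2-[(3S,6R)-6-methyl-6-[(3E,7E)-4,8,12-trimethyltrideca-3,7,11-trien-1-yl]-1,2-dioxan-3-yl]propan-1-ol | OC[C@H](C)[C@@H]1CC[C@@](C)(CC/C=C(\C)CC/C=C(\C)CCC=C(C)C)OO1 | intermediate
19 | (2R)-2-[(3S,6R)-6-methyl-6-[(3E,7E)-4,8,12-trimethyltrideca-3,7,11-trien-1-yl]-1,2-dioxan-3-yl]propanoic acid | OC(=O)[C@H](C)[C@@H]1CC[C@@](C)(CC/C=C(\C)CC/C=C(\C)CCC=C(C)C)OO1 | intermediate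
20 | methyl (2R)-2-[(3S,6R)-6-methyl-6-[(3E,7E)-4,8,12-trimethyltrideca-3,7,11-trien-1-yl]-1,2-dioxan-3-yl]propanoate | COC(=O)[C@H](C)[C@@H]1CC[C@@](C)(CC/C=C(\C)CC/C=C(\C)CCC=C(C)C)OO1 | target

Total step count: 12. Longest linear sequence: 10 steps (steps 1–5 and 8–12).

Steps most likely to fail

1. Step 8 (proposed new method). What may go wrong: capture of the β‑stannyl cation by the silylperoxy oxygen (1,2‑dioxolane formation) instead of destannylation, Lewis‑acid heterolysis of the O–O bond (Hock/Criegee‑type fragmentation), failure of the weakly nucleophilic vinylsilane to terminate on the ketone‑derived cation, and low facial discrimination between methyl and chain at C6. The fallback uses known reactions only, sets out from 10 and 3 and returns at 17; it does not control C6 either, so the two C6 epimers are separated at the end. Alkylation of the dianion of 3‑methylbut‑3‑en‑1‑ol (n‑BuLi, TMEDA) with 10 should give (6E,10E)-7,11,15-trimethyl-3-methylidenehexadeca-6,10,14-trien-1-ol F1, and Appel bromination (CBr4, PPh3) the bromide (6E,10E)-1-bromo-7,11,15-trimethyl-3-methylidenehexadeca-6,10,14-triene F2. Its Grignard reagent (Mg, THF) adds to aldehyde 3 to give (2S,9E,13E)-1-[(tert-butyldiphenylsilyl)oxy]-2,10,14,18-tetramethyl-6-methylidenenonadeca-9,13,17-trien-3-ol F3 as a C3 epimer mixture, which Dess–Martin oxidation converts into the ketone (2S,9E,13E)-1-[(tert-butyldiphenylsilyl)oxy]-2,10,14,18-tetramethyl-6-methylidenenonadeca-9,13,17-trien-3-one F4. Felkin‑controlled reduction with LiBH(s-Bu)3 at −78 °C should give the 2,3‑anti alcohol (2S,3R,9E,13E)-1-[(tert-butyldiphenylsilyl)oxy]-2,10,14,18-tetramethyl-6-methylidenenonadeca-9,13,17-trien-3-ol F5, and MsCl/Et3N its methanesulfonate F6. Mukaiyama–Isayama hydroperoxysilylation (Co(thd)2 cat., thd = 2,2,6,6-tetramethylheptane-3,5-dionate, O2, Et3SiH), which prefers the 1,1‑disubstituted olefin, should give the tertiary triethylsilyl peroxide (2S,3R,9E,13E)-1-[(tert-butyldiphenylsilyl)oxy]-2,6,10,14,18-pentamethyl-6-[(triethylsilyl)peroxy]nonadeca-9,13,17-trien-3-yl methanesulfonate F7 as both C6 epimers. Buffered Bu4NF/AcOH at 0 °C frees the hydroperoxide (2S,3R,9E,13E)-1-[(tert-butyldiphenylsilyl)oxy]-6-hydroperoxy-2,6,10,14,18-pentamethylnonadeca-9,13,17-trien-3-yl methanesulfonate F8 with the TBDPS ether kept. CsOH·H2O in DMF then closes the 1,2‑dioxane by intramolecular SN2 displacement with inversion at C3, giving 17 and its C6 epimer.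

2. Step 4. What may go wrong: over‑exchange to the geminal dihydroperoxide or to a bis(alkoxyalkyl) peroxide, and acid‑promoted loss of the hydroperoxide group during isolation. The fallback sets out from 3 and returns at 5. Wittig methoxymethylenation (Ph3P(Cl)CH2OMe, NaN(SiMe3)2, THF) gives the enol ether tert-butyl{[(2R)-4-methoxy-2-methylbut-3-en-1-yl]oxy}diphenylsilane F9 as an E/Z mixture. Ozonolysis in MeOH/CH2Cl2 at −78 °C cleaves it to methyl formate and the carbonyl oxide on the C3 side, which methanol traps to give 5 directly.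

3. Step 11. What may go wrong: base‑ or oxoammonium‑promoted Kornblum–DeLaMare cleavage at C3–H, or β‑elimination and C2 epimerisation while the transient β‑peroxy aldehyde sits in the aqueous medium. The fallback sets out from 18 and returns at 19, and splits the oxidation into two non‑basic stages with an isolated intermediate. Dess–Martin periodinane (NaHCO3‑buffered, CH2Cl2, 0 °C) gives the aldehyde (2R)-2-[(3S,6R)-6-methyl-6-[(3E,7E)-4,8,12-trimethyltrideca-3,7,11-trien-1-yl]-1,2-dioxan-3-yl]propanal F10, which is oxidised at once under Pinnick conditions (NaClO2, NaH2PO4, 2‑methylbut‑2‑ene, t‑BuOH/H2O) to 19.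

Further compounds
F1 | step 8 | (6E,10E)-7,11,15-trimethyl-3-methylidenehexadeca-6,10,14-trien-1-ol | OCCC(=C)CC/C=C(\C)CC/C=C(\C)CCC=C(C)C
F2 | step 8 | (6E,10E)-1-bromo-7,11,15-trimethyl-3-methylidenehexadeca-6,10,14-triene | BrCCC(=C)CC/C=C(\C)CC/C=C(\C)CCC=C(C)C
F3 | step 8 | (2S,9E,13E)-1-[(tert-butyldiphenylsilyl)oxy]-2,10,14,18-tetramethyl-6-methylidenenonadeca-9,13,17-trien-3-ol (C3 epimers) | CC(C)(C)[Si](c1ccccc1)(c1ccccc1)OC[C@H](C)C(O)CCC(=C)CC/C=C(\C)CC/C=C(\C)CCC=C(C)C
F4 | step 8 | (2S,9E,13E)-1-[(tert-butyldiphenylsilyl)oxy]-2,10,14,18-tetramethyl-6-methylidenenonadeca-9,13,17-trien-3-one | CC(C)(C)[Si](c1ccccc1)(c1ccccc1)OC[C@H](C)C(=O)CCC(=C)CC/C=C(\C)CC/C=C(\C)CCC=C(C)C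
F5 | step 8 | (2S,3R,9E,13E)-1-[(tert-butyldiphenylsilyl)oxy]-2,10,14,18-tetramethyl-6-methylidenenonadeca-9,13,17-trien-3-ol | CC(C)(C)[Si](c1ccccc1)(c1ccccc1)OC[C@H](C)[C@H](O)CCC(=C)CC/C=C(\C)CC/C=C(\C)CCC=C(C)C
F6 | step 8 | (2S,3R,9E,13E)-1-[(tert-butyldiphenylsilyl)oxy]-2,10,14,18-tetramethyl-6-methylidenenonadeca-9,13,17-trien-3-yl methanesulfonate | CC(C)(C)[Si](c1ccccc1)(c1ccccc1)OC[C@H](C)[C@H](OS(C)(=O)=O)CCC(=C)CC/C=C(\C)CC/C=C(\C)CCC=C(C)C
F7 | step 8 | (2S,3R,9E,13E)-1-[(tert-butyldiphenylsilyl)oxy]-2,6,10,14,18-pentamethyl-6-[(triethylsilyl)peroxy]nonadeca-9,13,17-trien-3-yl methanesulfonate (C6 epimers) | CC(C)(C)[Si](c1ccccc1)(c1ccccc1)OC[C@H](C)[C@H](OS(C)(=O)=O)CCC(C)(OO[Si](CC)(CC)CC)CC/C=C(\C)CC/C=C(\C)CCC=C(C)C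
F8 | step 8 | (2S,3R,9E,13E)-1-[(tert-butyldiphenylsilyl)oxy]-6-hydroperoxy-2,6,10,14,18-pentamethylnonadeca-9,13,17-trien-3-yl methanesulfonate (C6 epimers) | CC(C)(C)[Si](c1ccccc1)(c1ccccc1)OC[C@H](C)[C@H](OS(C)(=O)=O)CCC(C)(OO)CC/C=C(\C)CC/C=C(\C)CCC=C(C)C
F9 | step 4 | tert-butyl{[(2R)-4-methoxy-2-methylbut-3-en-1-yl]oxy}diphenylsilane (E/Z mixture) | CC(C)(C)[Si](c1ccccc1)(c1ccccc1)OC[C@H](C)C=COC
F10 | step 11 | (2R)-2-[(3S,6R)-6-methyl-6-[(3E,7E)-4,8,12-trimethyltrideca-3,7,11-trien-1-yl]-1,2-dioxan-3-yl]propanal | O=C[C@H](C)[C@@H]1CC[C@@](C)(CC/C=C(\C)CC/C=C(\C)CCC=C(C)C)OO1
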